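**Proposed synthesis of CNP0302517.1, 5-[(3S)-6-hydroxy-7,8-dimethoxychroman-3-yl]-2,3-dimethoxy-1,4-benzoquinone, by an oxygen-tethered Dötz benzannulation**

## Analysis of the target

- The target is an isoflavan-quinone: a chroman (benzo ring A fused to dihydropyran ring C) that carries a 2,3-dimethoxy-1,4-benzoquinone (ring B) at C3.
- Ring A is fully substituted except at C5: O1 on C8a, methoxy groups on C8 and C7, a free hydroxyl on C6, hydrogen on C5 and the C4 methylene on C4a.
- C3 is the only stereocentre and is S. It carries H, C2, C4 and the quinone carbon, so only absolute configuration has to be controlled and no second centre can relay it.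
- The dimethoxyquinone is a pair of vinylogous esters that bases, amines and halide nucleophiles attack. It also makes C3–H vinylogously acidic, so the stereocentre can be lost through a quinone methide tautomer once ring B is oxidised.
- Ring A is a para-alkoxyphenol whose para oxygen is O1. An oxidant that attacks it would open ring C.
- The difficulty is threefold: two arenes with six oxygen substituents between them sit at different oxidation levels; ring B must be raised to the quinone without touching ring A; and the four contiguous oxygens of ring A are awkward to install by aromatic substitution.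
- The strategy rests on the ring A pattern, with O1 on C8a para to the C6 hydroxyl and C5 unsubstituted. This is the output of a Dötz benzannulation in which the carbene alkoxy oxygen is O1, the carbene carbon is C8a, a carbonyl ligand becomes C6 with its free hydroxyl, a tethered alkyne supplies C4a and C5, and a 1,2-dimethoxyvinyl group supplies C8 and C7.

## Retrosynthetic reasoning

**24 from 23.** The last operation only removes the acetyl group from the C6 oxygen of 23. It is done by acid-catalysed solvolysis, because the quinone and the C3–H next to it should not meet base.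

**23 from 22.** Ring B of 23 is traced back to the 2,3,4,5-tetramethoxyphenyl group of 22. The two aryl–oxygen bonds at C2' and C5', the only para pair of methoxy groups, are exchanged in an oxidative demethylation. Carrying ring B as the tetramethyl ether makes it inert to organolithium reagents, to the carbene complex and to heat, so the quinone appears only after all C–C bonds are in place.

**22 from 21.** The acetyl group is put on the free C6 phenol of 21. It makes ring A harder to oxidise than ring B and blocks the para-alkoxyphenol to quinone pathway that would cleave O1–C8a.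

**21 from 19 (key disconnection).** Three bonds of ring A are cut: C8a–C4a, C5–C6 and C6–C7. This opens ring A and ring C together and leads to carbene complex 19.
- In 19 the carbene carbon is C8a, its alkoxy oxygen is O1, and the chain on O1 already contains C2, the C3 stereocentre, C4 and the terminal alkyne (C4a, C5).
- The cut is made here because it builds the hexasubstituted ring A with every oxygen in place and with the C6 hydroxyl free, from an acyclic chain whose only stereocentre is made earlier.
- The forward reaction has to insert the tethered alkyne and one carbonyl ligand and close both rings.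

**19 from 17 and 12.** The carbene carbon–O1 bond is cut, giving acyl chromate 17 and alcohol 12. Activation of 17 as acyloxycarbene 18 lets 12 add at the carbene carbon. The C2–O1 bond of 12 is never broken, so neither the stereocentre nor the β-aryl skeleton is at risk.

**17 from 13 and 14.** Cutting the bond between the acyl carbon and the vinyl carbon leads to vinyllithium 15 (from alkene 13) and a carbonyl ligand of 14, by way of lithium salt 16.
- 13 is taken as the E isomer. Each vinylic hydrogen is then syn to the methoxy group on the neighbouring carbon, which should guide the base.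
- In 15 the metal sits syn to that oxygen, so the anti arrangement that β-alkoxy vinyl anions need for fast β-elimination is absent. The Z isomer of 13 would give exactly that anti arrangement.
- The double-bond geometry does not reach the product, because C7 becomes an aromatic carbon.

**12 from 11, and 11 from 8 and 9.** The primary alcohol 12 comes from reduction of imide 11. The C3–C4 bond of 11 is cut to give the arylacetyl imide 8 and propargyl bromide 9, joined through enolate 10. This places the only stereocentre α to a carboxyl-derived carbon (the later C2), where a chiral auxiliary controls it reliably, and it brings in C4, C4a and C5 in one piece.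

**8 from 5 and 6; 5 from 4; 4 from 2 and 3; 2 from 1.** Imide 8 is the N-acyl derivative of auxiliary 6 and acid 5, made through mixed anhydride 7. Acid 5 comes from its tert-butyl ester 4. The aryl–CH2 bond of 4 is cut to bromide 2 and zinc enolate 3 (a cross-coupling). Bromide 2 comes from 1, whose two free positions are equivalent.

## Alternatives that were turned down

**Alternative 1: ring A ortho-quinone methide plus a chiral ammonium enolate.**
- Disconnection: C3–C4 and O1–C2 (as an ester bond), giving the ortho-quinone methide A2 and the ring B arylacetic acid A3.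
- Forward key step: fluoride unmasks A2 from a silylated benzylic precursor. The activated acid A3 is turned by a chiral isothiourea into a (Z)-ammonium enolate, which adds to the methylene of A2. The phenoxide then closes the lactone and releases the catalyst, giving dihydrocoumarin A1.
- For it: the stereocentre is set catalytically in the step that joins the two arenes. The end-game (three hydrogenolyses, then mild oxidation of the ring B hydroquinone) needs no strong oxidant. On convergence and on mildness of the final oxidation it is stronger than the chosen route.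
- Against it for this target:
  - A1 is at the wrong oxidation level at C2. The lactone must be reduced to a diol and ring C closed again.
  - During these steps C3–H is α to a carbonyl and benzylic, so the stereocentre is at its most epimerisable.
  - A2 carries three donor oxygens, which should make it a poor electrophile that is prone to self-condensation.
  - Both fragments need their oxygen patterns built by classical arene chemistry.
- Comparison: the chosen route gives up catalytic asymmetric induction. In return C2 is a methylene from the start, C3 is never α to a carbonyl after step 6, and ring A is assembled with its substitution pattern fixed by mechanism.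

**Alternative 2: quinone–chromene [3+2] addition to a pterocarpan, then C–O hydrogenolysis.**
- Disconnection: C3–C1', with a temporary bond from the ring B oxygen to C4, giving chromene A5 and quinone A6.
- Forward key step: a TADDOL complex of tetravalent titanium activates A6. C3 of A5 adds to an unsubstituted quinone carbon and the quinone oxygen captures the C4 benzylic cation, giving the cis-fused pterocarpan A4. Hydrogenolysis over Pd/C then cleaves the benzylic C4–O bond and the benzyl ether, and the resulting ring B hydroquinone is oxidised under mild conditions.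
- For it: it is by far the shortest route, roughly half the steps of the chosen one. Ring B arrives as a hydroquinone, so the final oxidation is trivial and selective. On step economy and end-game it is clearly stronger.
- Against it for this target:
  - Enantiocontrol depends on a stoichiometric chiral titanium complex, whose facial discrimination is expected to depend strongly on how the quinone binds.
  - A6 has two equivalent methoxy-flanked carbonyl groups and lower electrophilicity than a mono-alkoxyquinone.
  - Competing [2+2] and [5+2] adducts are plausible.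
  - An unsatisfactory enantiomeric ratio could not easily be upgraded on A4.
  - A5 still needs the fully oxygenated ring A to be made separately.
- Comparison: the chosen route is longer. It offers a stereocentre of predictable configuration, set by an auxiliary with separable diastereomers, and a de novo ring A.

**Alternative 3: oxa-1,6-addition to a vinylquinone with enantioselective protonation at C3.**
- Disconnection: O1–C2, giving the phenol-tethered 2-alkenylquinone A8.
- Forward key step: a cinchona-derived squaramide base promotes 6-endo addition of the ring A phenol oxygen to the terminal alkene carbon of A8. The resulting dienolate is protonated at C3 and gives A7, the silyl ether of the target.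
- For it: the quinone is present before the key step, so no late oxidation is needed. Only a desilylation follows. On directness after the key step it equals or beats the chosen route.
- Against it for this target:
  - The proton delivered in the enantio-determining step is the same vinylogously acidic C3–H that the basic catalyst can remove again.
  - The oxa-addition is reversible, so the product stereocentre sits under equilibrating conditions.
  - Protonation of an extended dienolate far from the catalyst's binding site is hard to control.
  - An uncatalysed background cyclisation of a phenol onto a vinylquinone is likely.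
  - A8 combines a vinylquinone (dimerisation, polymerisation) with an electron-rich phenol and is itself a demanding, fragile intermediate.
- Comparison: the chosen route sets C3 first by robust chemistry and never exposes it to base once ring B is a quinone.

Key step: step 9

## Route

Remark: 13 is assumed to be available as the pure E isomer (the alkene is sold as an E/Z mixture, from which it is taken by fractional distillation), and 3 is used as the purchased ethereal solution.

Step 1
Reactants: 1 1,2,3,4-tetramethoxybenzene
Product: 2 1-bromo-2,3,4,5-tetramethoxybenzene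
Conditions: NBS (1.0 equiv), MeCN, 0 °C → rt
Reagents that add atoms: N-bromosuccinimide, O=C1CCC(=O)N1Br
Why: Electrophilic aromatic bromination; the two free positions of 1 are equivalent and activated by the methoxy groups, so one equivalent of reagent should stop at the monobromide.

Step 2
Reactants: 2 1-bromo-2,3,4,5-tetramethoxybenzene; 3 (2-tert-butoxy-2-oxoethyl)zinc chloride, ClZnCH2CO2tBu
Product: 4 tert-butyl 2-(2,3,4,5-tetramethoxyphenyl)acetate
Conditions: Pd(dba)2 (2 mol%), XPhos (4 mol%), THF, 50 °C
Reagents that add atoms: none
Why: Negishi-type cross-coupling of a Reformatsky reagent with an aryl bromide (ester α-arylation); the neutral zinc enolate needs no strong base and the tert-butyl ester suppresses Claisen condensation.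

Step 3
Reactants: 4 tert-butyl 2-(2,3,4,5-tetramethoxyphenyl)acetate
Product: 5 2-(2,3,4,5-tetramethoxyphenyl)acetic acid
Conditions: TFA, CH2Cl2, 0 °C → rt
Reagents that add atoms: none
Why: Acidolysis of a tert-butyl ester with loss of the tert-butyl group as an alkene; aryl methyl ethers are stable to this acid.

Step 4
Reactants: 5 2-(2,3,4,5-tetramethoxyphenyl)acetic acid; 6 (4S)-4-benzyl-1,3-oxazolidin-2-one
Product: 8 (4S)-4-benzyl-3-[2-(2,3,4,5-tetramethoxyphenyl)acetyl]-1,3-oxazolidin-2-one, via mixed pivalic anhydride 7 (not isolated)
Conditions: t-BuCOCl, Et3N, THF, −20 °C; then LiCl, 6, −20 °C → rt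
Reagents that add atoms: none
Why: N-acylation of the oxazolidinone through a mixed anhydride with LiCl/amine activation; the auxiliary attacks the unhindered arylacetyl carbonyl and not the pivaloyl carbonyl.

Step 5
Reactants: 8 (4S)-4-benzyl-3-[2-(2,3,4,5-tetramethoxyphenyl)acetyl]-1,3-oxazolidin-2-one; 9 propargyl bromide (3-bromoprop-1-yne)
Product: 11 (4S)-4-benzyl-3-[(2S)-2-(2,3,4,5-tetramethoxyphenyl)pent-4-ynoyl]-1,3-oxazolidin-2-one, via sodium Z-enolate 10 (not isolated)
Conditions: NaN(SiMe3)2 (1.05 equiv), THF, −78 °C; then 9 (3 equiv), −78 → −40 °C; AcOH quench at −78 °C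
Reagents that add atoms: none
Why: Evans asymmetric alkylation: the chelated (Z)-enolate is attacked by 9 on the face opposite the benzyl group of the (4S)-auxiliary, which sets the later C3 as S; the reactive propargylic bromide compensates for the lower nucleophilicity of the aryl-stabilised enolate, and the cold acidic quench guards the acidic α-hydrogen of 11.

Step 6
Reactants: 11 (4S)-4-benzyl-3-[(2S)-2-(2,3,4,5-tetramethoxyphenyl)pent-4-ynoyl]-1,3-oxazolidin-2-one
Product: 12 (2S)-2-(2,3,4,5-tetramethoxyphenyl)pent-4-yn-1-ol
Conditions: LiBH4, H2O (1 equiv), Et2O, 0 °C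
Reagents that add atoms: none
Why: Reductive cleavage of an N-acyl oxazolidinone by hydride attack at the exocyclic carbonyl; the stereocentre is no longer enolisable afterwards, it keeps the descriptor S because CH2OH takes the rank of the acyl group, and the auxiliary is recovered.

Step 7
Reactants: 13 (E)-1,2-dimethoxyethene; 14 chromium hexacarbonyl, Cr(CO)6
Product: 17 tetramethylammonium pentacarbonyl[(2E)-2,3-dimethoxyprop-2-enoyl]chromate, via vinyllithium 15 (not isolated), via lithium acyl chromate 16 (not isolated)
Conditions: t-BuLi (0.95 equiv), THF, −78 °C; then Cr(CO)6, −78 → 0 °C; then Me4NBr, H2O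
Reagents that add atoms: tetramethylammonium bromide, C[N+](C)(C)C.[Br-]
Why: α-Lithiation of an enol ether followed by Fischer carbene synthesis (addition of the vinyllithium to a carbonyl ligand); in the E alkene the neighbouring methoxy group is syn to the hydrogen removed and then to lithium, which assists metalation and leaves no anti-periplanar leaving group; cation exchange gives a storable, CH2Cl2-soluble salt.

Step 8
Reactants: 17 tetramethylammonium pentacarbonyl[(2E)-2,3-dimethoxyprop-2-enoyl]chromate; 12 (2S)-2-(2,3,4,5-tetramethoxyphenyl)pent-4-yn-1-ol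
Product: 19 pentacarbonyl{[(1E)-1,2-dimethoxyethenyl][(2S)-2-(2,3,4,5-tetramethoxyphenyl)pent-4-yn-1-yloxy]methylidene}chromium, via acetoxycarbene complex 18 (not isolated)
Conditions: AcBr (1.0 equiv), CH2Cl2, −40 °C; then 12 (0.9 equiv), −40 → −10 °C; rapid chromatography under Ar
Reagents that add atoms: none
Why: Alkoxy exchange through an acyloxycarbene: O-acylation of the acyl chromate makes the carbene carbon strongly electrophilic and the primary alcohol displaces acetate by addition–elimination; the C–O bond of 12 is not broken, so the stereocentre and the β-aryl skeleton are untouched.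

Step 9
Reactants: 19 pentacarbonyl{[(1E)-1,2-dimethoxyethenyl][(2S)-2-(2,3,4,5-tetramethoxyphenyl)pent-4-yn-1-yloxy]methylidene}chromium
Product: 21 (3S)-7,8-dimethoxy-3-(2,3,4,5-tetramethoxyphenyl)-3,4-dihydro-2H-chromen-6-ol, via tricarbonylchromium arene complex 20 (not isolated)
Conditions: THF (0.01 M), 60 °C, Ar; then air, rt
Reagents that add atoms: none
Why: Intramolecular Dötz benzannulation of an alkenyl(alkoxy)carbene complex of zerovalent chromium that carries its alkyne on the alkoxy oxygen, which is the closest known reaction type. Thermal loss of one cis carbonyl ligand opens a site for the tethered alkyne, which inserts into the Cr=C bond; the three-carbon tether lets only the internal alkyne carbon reach the carbene carbon, so C8a–C4a forms and ring C closes in a 6-exo-dig sense with C5 left on chromium. Insertion of one carbonyl ligand into the new vinylcarbene forms C5–C6 and gives a chromium-bound dienylketene whose ketene carbon is C6. A thermal 6π-electrocyclisation onto the methoxy-bearing vinyl carbon C7 forms C6–C7 and closes ring A, and tautomerisation of the cyclohexadienone gives the C6 phenol as complex 20, which air decomplexes. No stereocentre is formed, and C3 lies outside the reacting array, is not enolisable and should be carried through unchanged. The regiochemistry (hydrogen at C5, chain at C4a) is fixed by the tether, and the new C4a=C8a bond is held inside ring C with the cis geometry that the cyclisation needs. Benzannulation should be favoured over cyclopentannulation by the combination of chromium, an alkoxycarbene, an ether solvent and moderate temperature, and high dilution holds back intermolecular alkyne incorporation.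

Step 10
Reactants: 21 (3S)-7,8-dimethoxy-3-(2,3,4,5-tetramethoxyphenyl)-3,4-dihydro-2H-chromen-6-ol
Product: 22 (3S)-7,8-dimethoxy-3-(2,3,4,5-tetramethoxyphenyl)-3,4-dihydro-2H-chromen-6-yl acetate
Conditions: Ac2O, pyridine, DMAP (cat.), CH2Cl2, 0 °C → rt
Reagents that add atoms: acetic anhydride, CC(=O)OC(C)=O
Why: DMAP-catalysed O-acylation of a phenol; the acetoxy group makes ring A harder to oxidise than ring B and blocks oxidation of the para-alkoxyphenol, which would open ring C.

Step 11
Reactants: 22 (3S)-7,8-dimethoxy-3-(2,3,4,5-tetramethoxyphenyl)-3,4-dihydro-2H-chromen-6-yl acetate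
Product: 23 (3S)-3-(4,5-dimethoxy-3,6-dioxocyclohexa-1,4-dien-1-yl)-7,8-dimethoxy-3,4-dihydro-2H-chromen-6-yl acetate
Conditions: (NH4)2Ce(NO3)6 (2.2 equiv), MeCN–H2O, 0 °C, short reaction time
Reagents that add atoms: water, O
Why: Oxidative demethylation of a para-dimethoxyarene by tetravalent cerium through the arene radical cation, with water adding at C2' and C5' and two methoxy groups leaving; ring B is the more electron-rich ring and the only one with a para pair of methoxy groups, while ring A carries the acetoxy group and has no such pair; the acidic medium leaves C3 untouched.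

Step 12
Reactants: 23 (3S)-3-(4,5-dimethoxy-3,6-dioxocyclohexa-1,4-dien-1-yl)-7,8-dimethoxy-3,4-dihydro-2H-chromen-6-yl acetate
Product: 24 5-[(3S)-6-hydroxy-7,8-dimethoxy-3,4-dihydro-2H-chromen-3-yl]-2,3-dimethoxycyclohexa-2,5-diene-1,4-dione (CNP0302517.1)
Conditions: TsOH·H2O (0.3 equiv), MeOH, rt → 40 °C
Reagents that add atoms: none
Why: Acid-catalysed transesterification of an aryl acetate with methanol; acid is chosen because the methoxyquinone and the C3–H next to it are base-sensitive, any exchange of the quinone methoxy groups with the solvent is degenerate, and a sulfonic acid brings no halide that could add to the quinone.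

## Compound list

1 | 1,2,3,4-tetramethoxybenzene | COc1ccc(OC)c(OC)c1OC | starting material
2 | 1-bromo-2,3,4,5-tetramethoxybenzene | COc1cc(Br)c(OC)c(OC)c1OC | intermediate
3 | (2-tert-butoxy-2-oxoethyl)zinc chloride, ClZnCH2CO2tBu | CC(C)(C)OC(=O)C[Zn]Cl | starting material
4 | tert-butyl 2-(2,3,4,5-tetramethoxyphenyl)acetate | COc1cc(CC(=O)OC(C)(C)C)c(OC)c(OC)c1OC | intermediate
5 | 2-(2,3,4,5-tetramethoxyphenyl)acetic acid | COc1cc(CC(=O)O)c(OC)c(OC)c1OC | intermediate
6 | (4S)-4-benzyl-1,3-oxazolidin-2-one | O=C1N[C@@H](Cc2ccccc2)CO1 | starting material
7 | 2,2-dimethylpropanoic 2-(2,3,4,5-tetramethoxyphenyl)acetic anhydride | COc1cc(CC(=O)OC(=O)C(C)(C)C)c(OC)c(OC)c1OC | intermediate (not isolated)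
8 | (4S)-4-benzyl-3-[2-(2,3,4,5-tetramethoxyphenyl)acetyl]-1,3-oxazolidin-2-one | COc1cc(CC(=O)N2[C@@H](Cc3ccccc3)COC2=O)c(OC)c(OC)c1OC | intermediate
9 | propargyl bromide (3-bromoprop-1-yne) | C#CCBr | starting material
10 | sodium (Z)-enolate of 8 | COc1cc(/C=C(\[O-])N2[C@@H](Cc3ccccc3)COC2=O)c(OC)c(OC)c1OC.[Na+] | intermediate (not isolated)
11 | (4S)-4-benzyl-3-[(2S)-2-(2,3,4,5-tetramethoxyphenyl)pent-4-ynoyl]-1,3-oxazolidin-2-one | COc1cc([C@H](CC#C)C(=O)N2[C@@H](Cc3ccccc3)COC2=O)c(OC)c(OC)c1OC | intermediate
12 | (2S)-2-(2,3,4,5-tetramethoxyphenyl)pent-4-yn-1-ol | OC[C@H](c1cc(OC)c(OC)c(OC)c1OC)CC#C | intermediate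
13 | (E)-1,2-dimethoxyethene | CO/C=C/OC | starting material
14 | chromium hexacarbonyl, Cr(CO)6 | O=C=[Cr](=C=O)(=C=O)(=C=O)(=C=O)=C=O | starting material
15 | [(1E)-1,2-dimethoxyethenyl]lithium | [Li]/C(OC)=C\OC | intermediate (not isolated)
16 | lithium pentacarbonyl[(2E)-2,3-dimethoxyprop-2-enoyl]chromate | [Li+].[O-]C(/C(OC)=C\OC)=[Cr](=C=O)(=C=O)(=C=O)(=C=O)=C=O | intermediate (not isolated)
17 | tetramethylammonium pentacarbonyl[(2E)-2,3-dimethoxyprop-2-enoyl]chromate | C[N+](C)(C)C.[O-]C(/C(OC)=C\OC)=[Cr](=C=O)(=C=O)(=C=O)(=C=O)=C=O | intermediate
18 | pentacarbonyl{(acetyloxy)[(1E)-1,2-dimethoxyethenyl]methylidene}chromium | CC(=O)OC(/C(OC)=C\OC)=[Cr](=C=O)(=C=O)(=C=O)(=C=O)=C=O | intermediate (not isolated)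
19 | pentacarbonyl{[(1E)-1,2-dimethoxyethenyl][(2S)-2-(2,3,4,5-tetramethoxyphenyl)pent-4-yn-1-yloxy]methylidene}chromium | O=C=[Cr](=C=O)(=C=O)(=C=O)(=C=O)=C(OC[C@H](c1cc(OC)c(OC)c(OC)c1OC)CC#C)/C(OC)=C\OC | intermediate
20 | tricarbonyl[η6-(3S)-7,8-dimethoxy-3-(2,3,4,5-tetramethoxyphenyl)-3,4-dihydro-2H-chromen-6-ol]chromium, metal on ring A, written as its components | COc1cc([C@H]2COc3c(cc(O)c(OC)c3OC)C2)c(OC)c(OC)c1OC.[Cr].[C-]#[O+].[C-]#[O+].[C-]#[O+] | intermediate (not isolated)
21 | (3S)-7,8-dimethoxy-3-(2,3,4,5-tetramethoxyphenyl)-3,4-dihydro-2H-chromen-6-ol | COc1cc([C@H]2COc3c(cc(O)c(OC)c3OC)C2)c(OC)c(OC)c1OC | intermediate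
22 | (3S)-7,8-dimethoxy-3-(2,3,4,5-tetramethoxyphenyl)-3,4-dihydro-2H-chromen-6-yl acetate | COc1cc([C@H]2COc3c(cc(OC(C)=O)c(OC)c3OC)C2)c(OC)c(OC)c1OC | intermediate
23 | (3S)-3-(4,5-dimethoxy-3,6-dioxocyclohexa-1,4-dien-1-yl)-7,8-dimethoxy-3,4-dihydro-2H-chromen-6-yl acetate | COC1=C(OC)C(=O)C([C@H]2COc3c(cc(OC(C)=O)c(OC)c3OC)C2)=CC1=O | intermediate
24 | 5-[(3S)-6-hydroxy-7,8-dimethoxy-3,4-dihydro-2H-chromen-3-yl]-2,3-dimethoxycyclohexa-2,5-diene-1,4-dione | COC1=C(OC)C(=O)C([C@H]2COc3c(cc(O)c(OC)c3OC)C2)=CC1=O | target

## Step count and least certain steps

Total step count: 12. Longest linear sequence: 11 steps (1 → 2 → 4 → 5 → 8 → 11 → 12 → 19 → 21 → 22 → 23 → 24). Step 7 is a one-step side branch that supplies 17.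

**Step 9 (key step).**
- What may go wrong:
  - Cyclisation without carbonyl insertion (cyclopentannulation), or diversion to furan-type products, encouraged by the donor-rich vinyl group.
  - Chelation of the cis β-methoxy group to chromium, slowing alkyne uptake.
  - Intermolecular insertion and oligomerisation of the terminal alkyne.
  - Oxidation of the electron-rich phenol during decomplexation in air.
- Fallback: the classical isoflavan assembly, setting out from imide 8 and returning at 21.
  - The sodium enolate 10 would be alkylated with the separately prepared ring A electrophile 1-(benzyloxy)-5-(bromomethyl)-2,3-dimethoxy-4-(methoxymethoxy)benzene F1. The same auxiliary control gives the alkylated imide F2.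
  - LiBH4 reduction would give the primary alcohol F3.
  - Acidic methanolysis of the methoxymethyl ether would free the phenol F4.
  - A Mitsunobu cyclisation (PPh3, diisopropyl azodicarboxylate, THF) would close ring C through O1–C2 to the 6-O-benzyl chroman F5.
  - Hydrogenolysis (H2, Pd/C) would give 21.

**Step 7.**
- What may go wrong:
  - β-Elimination of methoxide from vinyllithium 15 while the mixture is warmed for the addition to Cr(CO)6.
  - Incomplete metalation, which leaves t-BuLi to add to the metal carbonyl itself.
- Fallback: no vinyl anion is used. The route sets out from Cr(CO)6 14 and returns at 21.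
  - Commercial methyl methoxyacetate would be formylated (methyl formate, NaH) and O-methylated (Me2SO4) to methyl (2Z)-2,3-dimethoxyprop-2-enoate F6.
  - Saponification with LiOH would give the acid F7, and oxalyl chloride would give the acid chloride F8.
  - 14 would be reduced with C8K to K2Cr(CO)5 F9 and acylated with F8 at −78 °C.
  - Cation exchange would give the tetramethylammonium acyl chromate F10, the Z isomer of 17.
  - Treatment as in step 8 with AcBr and 12 would give the Z-configured carbene complex F11.
  - Heating F11 as in step 9 should give 21, because the double-bond geometry is lost when C7 becomes aromatic.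

**Step 8.**
- What may go wrong:
  - Thermal decomposition of acetoxycarbene 18 before the β-branched alcohol has added.
  - Competing acetylation of 12.
  - Conjugate addition of the alcohol to the vinylcarbene.
- Fallback: the polarity of the C–O bond formation is reversed. The route sets out from 12 and returns at 19.
  - 12 would be converted (Tf2O, 2,6-di-tert-butyl-4-methylpyridine, CH2Cl2, −78 °C) into the primary triflate F12.
  - F12 would O-alkylate the acyl chromate 17 at low temperature to give 19 directly.

**Step 11.**
- What may go wrong:
  - Competing single-electron oxidation of the acetylated but still trialkoxy-substituted ring A.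
  - ortho-Quinone formation on ring B.
  - Loss of the acetate in the acidic aqueous oxidant, followed by oxidative opening of ring C.
- Fallback: a more electron-poor, hydrolysis-resistant and reductively removable group. The route sets out from 21 and returns at 24.
  - 21 would be converted (2,2,2-trichloroethyl chloroformate, pyridine) into the trichloroethyl carbonate F13.
  - Oxidation as in step 11 would give the carbonate-protected quinone F14.
  - Zn in AcOH/THF would remove the carbonate and at the same time reduce ring B to the hydroquinone F15.
  - Stirring F15 in air (or brief treatment with Ag2O) would reoxidise only the ring B hydroquinone and give 24.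

## Further compounds

F1 | step 9 | 1-(benzyloxy)-5-(bromomethyl)-2,3-dimethoxy-4-(methoxymethoxy)benzene | BrCc1cc(OCc2ccccc2)c(OC)c(OC)c1OCOC
F2 | step 9 | (4S)-4-benzyl-3-[(2S)-3-[5-(benzyloxy)-3,4-dimethoxy-2-(methoxymethoxy)phenyl]-2-(2,3,4,5-tetramethoxyphenyl)propanoyl]-1,3-oxazolidin-2-one | COc1cc([C@H](Cc2cc(OCc3ccccc3)c(OC)c(OC)c2OCOC)C(=O)N2[C@@H](Cc3ccccc3)COC2=O)c(OC)c(OC)c1OC
F3 | step 9 | (2S)-3-[5-(benzyloxy)-3,4-dimethoxy-2-(methoxymethoxy)phenyl]-2-(2,3,4,5-tetramethoxyphenyl)propan-1-ol | OC[C@H](c1cc(OC)c(OC)c(OC)c1OC)Cc1cc(OCc2ccccc2)c(OC)c(OC)c1OCOC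
F4 | step 9 | 4-(benzyloxy)-6-[(2S)-3-hydroxy-2-(2,3,4,5-tetramethoxyphenyl)propyl]-2,3-dimethoxyphenol | OC[C@H](c1cc(OC)c(OC)c(OC)c1OC)Cc1cc(OCc2ccccc2)c(OC)c(OC)c1O
F5 | step 9 | (3S)-6-(benzyloxy)-7,8-dimethoxy-3-(2,3,4,5-tetramethoxyphenyl)-3,4-dihydro-2H-chromene | COc1cc([C@H]2COc3c(cc(OCc4ccccc4)c(OC)c3OC)C2)c(OC)c(OC)c1OC
F6 | step 7 | methyl (2Z)-2,3-dimethoxyprop-2-enoate | CO/C=C(\OC)C(=O)OC
F7 | step 7 | (2Z)-2,3-dimethoxyprop-2-enoic acid | CO/C=C(\OC)C(=O)O
F8 | step 7 | (2Z)-2,3-dimethoxyprop-2-enoyl chloride | CO/C=C(\OC)C(=O)Cl
F9 | step 7 | dipotassium pentacarbonylchromate, K2Cr(CO)5 | [K+].[K+].O=C=[Cr-2](=C=O)(=C=O)(=C=O)=C=O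
F10 | step 7 | tetramethylammonium pentacarbonyl[(2Z)-2,3-dimethoxyprop-2-enoyl]chromate | C[N+](C)(C)C.[O-]C(/C(OC)=C/OC)=[Cr](=C=O)(=C=O)(=C=O)(=C=O)=C=O
F11 | step 7 | pentacarbonyl{[(1Z)-1,2-dimethoxyethenyl][(2S)-2-(2,3,4,5-tetramethoxyphenyl)pent-4-yn-1-yloxy]methylidene}chromium | O=C=[Cr](=C=O)(=C=O)(=C=O)(=C=O)=C(OC[C@H](c1cc(OC)c(OC)c(OC)c1OC)CC#C)/C(OC)=C/OC
F12 | step 8 | (2S)-2-(2,3,4,5-tetramethoxyphenyl)pent-4-yn-1-yl trifluoromethanesulfonate | O=S(=O)(OC[C@H](c1cc(OC)c(OC)c(OC)c1OC)CC#C)C(F)(F)F
F13 | step 11 | (3S)-7,8-dimethoxy-3-(2,3,4,5-tetramethoxyphenyl)-3,4-dihydro-2H-chromen-6-yl 2,2,2-trichloroethyl carbonate | COc1cc([C@H]2COc3c(cc(OC(=O)OCC(Cl)(Cl)Cl)c(OC)c3OC)C2)c(OC)c(OC)c1OC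
F14 | step 11 | (3S)-3-(4,5-dimethoxy-3,6-dioxocyclohexa-1,4-dien-1-yl)-7,8-dimethoxy-3,4-dihydro-2H-chromen-6-yl 2,2,2-trichloroethyl carbonate | COC1=C(OC)C(=O)C([C@H]2COc3c(cc(OC(=O)OCC(Cl)(Cl)Cl)c(OC)c3OC)C2)=CC1=O
F15 | step 11 | 2-[(3S)-6-hydroxy-7,8-dimethoxy-3,4-dihydro-2H-chromen-3-yl]-5,6-dimethoxybenzene-1,4-diol | COc1c(O)cc([C@H]2COc3c(cc(O)c(OC)c3OC)C2)c(O)c1OC
A1 | alternative 1 | (3S)-6-benzyloxy-3-[2,5-bis(benzyloxy)-3,4-dimethoxyphenyl]-7,8-dimethoxychroman-2-one | O=C1Oc2c(cc(OCc3ccccc3)c(OC)c2OC)C[C@H]1c1cc(OCc2ccccc2)c(OC)c(OC)c1OCc1ccccc1
A2 | alternative 1 | 4-(benzyloxy)-2,3-dimethoxy-6-methylidenecyclohexa-2,4-dien-1-one | C=C1C=C(OCc2ccccc2)C(OC)=C(OC)C1=O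
A3 | alternative 1 | 2-[2,5-bis(benzyloxy)-3,4-dimethoxyphenyl]acetic acid | OC(=O)Cc1cc(OCc2ccccc2)c(OC)c(OC)c1OCc1ccccc1
A4 | alternative 2 | cis-fused 2-benzyloxy-3,4,9,10-tetramethoxypterocarpan-8-ol with the target configuration at the carbon that becomes C3 | Oc1cc2c(c(OC)c1OC)O[C@@H]1c3cc(OCc4ccccc4)c(OC)c(OC)c3OC[C@H]21
A5 | alternative 2 | 6-(benzyloxy)-7,8-dimethoxy-2H-chromene | C1=Cc2cc(OCc3ccccc3)c(OC)c(OC)c2OC1
A6 | alternative 2 | 2,3-dimethoxycyclohexa-2,5-diene-1,4-dione | COC1=C(OC)C(=O)C=CC1=O
A7 | alternative 3 | 5-[(3S)-6-(tert-butyldimethylsilyloxy)-7,8-dimethoxy-3,4-dihydro-2H-chromen-3-yl]-2,3-dimethoxycyclohexa-2,5-diene-1,4-dione | COC1=C(OC)C(=O)C([C@H]2COc3c(cc(O[Si](C)(C)C(C)(C)C)c(OC)c3OC)C2)=CC1=O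
A8 | alternative 3 | 5-[3-[5-(tert-butyldimethylsilyloxy)-2-hydroxy-3,4-dimethoxyphenyl]prop-1-en-2-yl]-2,3-dimethoxycyclohexa-2,5-diene-1,4-dione | COC1=C(OC)C(=O)C(C(=C)Cc2cc(O[Si](C)(C)C(C)(C)C)c(OC)c(OC)c2O)=CC1=O
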